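in all of them: free catalyst 3.0 mM

| flask | substrate | time | remark |
|---|---|---|---|
| beta | 0.020 M (fed, over 24.0 s) | 30 s | all but substrate at the start; substrate goes in evenly over 24.0 s, the run ends at 30 s |
| gamma | 0.020 M |  | one stirred flow tank at steady state, fed with the mixture as stated, mean residence time 150 s |
| zeta | 0.020 M |  | one stirred flow tank at steady state, fed with the mixture as stated, mean residence time 30 s |
| eta | 0.020 M | 30 s | everything together in a closed stirred flask, run for 30 s |

    substrate + free catalyst ⇌ target + free catalyst, rate k1*[substrate]*[free catalyst] forward; the back reaction follows from the equilibrium constant (K1 = 28, k1 = 311 M⁻¹ s⁻¹)
    target + free catalyst ⇌ isomer of the product + free catalyst, rate k2*[free catalyst]*[target] forward; the back reaction follows from the equilibrium constant (K2 = 0.441, k2 = 1.70 M⁻¹ s⁻¹)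
    isomer of the product ⇌ substrate (k3 = 0.0411 s⁻¹)
    free catalyst → spent catalyst (k4 = 8.00 × 10⁻⁵ s⁻¹)

- the stated concentrations are those of everything mixed, before any reaction; amounts are the same in each set-up
- the feed brings no volume worth counting
- run time (beta): 30 s

- the set-up with the highest share of target in all that became target or isomer of the product, at the outlet or at the end ("none" if the first two lie within 2 percentage points) (beta / gamma / zeta / eta / none)
- share of target in all that became target or isomer of the product, at the outlet or at the end, beta
- share of target in all that became target or isomer of the product, at the outlet or at the end, gamma
- share of target in all that became target or isomer of the product, at the outlet or at the end, zeta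
- share of target in all that became target or isomer of the product, at the outlet or at the end, eta

- I reckoned the leftover: the few points by which the share of target stands below its equilibrium value. I followed this correction instead of the whole share.
- Substrate leaves by two pseudo-first-order routes: to target at 0.933 s⁻¹, and to isomer of the product, through the reverse of the isomer-to-substrate step, at 0.508 s⁻¹. The first-formed share of target is therefore 64.8%.
- The equilibrium share is 69.4%, so kinetic and thermodynamic control stand apart by a gap of 4.6 percentage points.
- Target and isomer of the product exchange directly over free catalyst and also by way of substrate. Adding the exchange rates in both directions gave 0.0550 s⁻¹.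
- Its inverse, 18.2 s, is the share relaxation time, the mean life of the gap. The mean life of substrate on these two forward routes is 0.694 s, far less than this, so I let the gap open at once. I held [free catalyst] as charged because its loss constant is far smaller than the relaxation rate.
- The first setting is time in the closed flask, eta. The gap shrinks exponentially over 30 s, which gave me 68.5%.
- The second setting is dosing, in beta. Portions enter evenly over 24.0 s, so their decay factors must be averaged, and this gave me 67.6%.
- The third setting is residence time in a flow tank, where mixed ages divide the gap by one plus the residence time over the relaxation time. Zeta, whose residence time equals 30 s, gave me 67.7%, and gamma, at 150 s, gave me 68.9%.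
- By my reckoning gamma and eta led, 0.39 points apart, which is less than the margin, so I answered none.
- The forecast gave 67.5% for beta, 68.9% for gamma, 67.6% for zeta and 68.5% for eta, with none as the choice, “the residence or age of the material setting the order”.
- The simulation gave 67.5% for beta, 68.9% for gamma, 67.6% for zeta and 68.5% for eta, and the choice was none. The share relaxation time was shorter than the 30 s of eta, and eta ended with target at 66.8% of the substrate charged. Beta, left until 300 s, ran for 16.5 relaxation times and stood at a share of 69.4%.

The constants were chosen freely; the result is computed.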